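The decision is when to stop this flask if open intermediate is what we want, since it takes twice the reagent of the red run.

- red: starting material 20 mM; partner 0.90 equiv; reagent 0.65 equiv; run made earlier
- flask: starting material 20 mM; partner 0.900 equiv; reagent 1.30 equiv; time 8.0 h

red run (percent of the starting material charged)

| time / min | open intermediate / % | target / % | starting material / % |
|---|---|---|---|
| 8.00 | 10.1 | 1.8 | 77.1 |
| 15.0 | 6.9 | 1.8 | 67.7 |
| 25.0 | 3.4 | 5.4 | 60.8 |
| 30.0 | 3.6 | 5.2 | 60.5 |
| 40.0 | 0 | 3.5 | 57.6 |
| 50.0 | 1.5 | 3.6 | 58.0 |

(each reading ± 1 percentage point)

- percent here means starting material units held: one side product counts as two
- the earlier runs were read with a standard deviation of 1 percentage point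
- on the list of suspects stand: starting material + reagent -> open intermediate; reagent + partner -> second intermediate; open intermediate + second intermediate -> target; 2 second intermediate -> homo product; starting material + open intermediate -> side product

1. the best time, 8.0 h at the latest, for open intermediate
2. the amount of open intermediate, in percent of the starting material charged, at that time

Two chemists disagree. The first looks at the step that makes open intermediate, which is first order in reagent. For him, more reagent runs the same curve on a faster clock. This flask then peaks at 0.0667 h, about as high as the top red reading, 10.1%.

The second, whom I join, looks at how reagent itself is used. It reacts with partner and starting material, charged at 18.0 mM and 20 mM in both flasks. Its early lifetime therefore stays as it was. Open intermediate is lost to starting material, whose charge also stays. Target is a small drain, with a red reading of 1.8% at 8.00 min, less than open intermediate. On this view the early curve grows in height and keeps its time.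

The quantity to carry is the peak yield per equivalent of reagent, at fixed partner and starting material. The red reading at 8.00 min, taken with a standard deviation of 1 percentage point, gives 15.5% per equivalent. So I expect 20.2% in this flask, near 0.13 h.

The forecast gives 20% at 0.15 h, adding “The peak is broad, so the time is uncertain”.

This flask peaks at 0.120 h with 19.4%. That time lies nearer to the red reading's time than to the faster clock's.

    starting material + reagent → open intermediate (k = 3.60 /M/min)
    reagent + partner → second intermediate (k = 8.10 /M/min)
    open intermediate + second intermediate → target (k = 5.10 /M/min)
    2 second intermediate → homo product (k = 6.90 /M/min)
    starting material + open intermediate → side product (k = 5.70 /M/min)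

At 0.120 h, the best time of this flask, reagent is down to 35.3% of its own charge. In the neighbouring flask with 5.20 equiv of reagent, other charges held, the yield per equivalent gives 80.6%. That flask gives 54.7%, which is lower. Reagent is in excess in that neighbouring flask, the pseudo-first-order case, and this is the ground of the first chemist's clock. His height does not carry over, since that peak stands higher than the top red reading. At 8.00 h that neighbouring flask holds 66% of its reagent and 0% of its starting material.

The data stem from a simulated flask for an exercise, and the scatter is random.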